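Slowness marks the earlier runs. In cedar, ash, birch and maple alike, starting material stands near 55.6% at 3.00 h, a first-order fall with k = 0.196 h⁻¹ and a half-life of 3.54 h. Target lags behind it, with cedar reading 0.6% at 2.00 h. From cedar to maple the partner charge grows by a factor 1.47 and target at 3.00 h by 1.44, although maple holds more starting material.

| flask | starting material | partner | remark | time |
|---|---|---|---|---|
| cedar | 0.11 M | 0.15 M (in portions, 3) | run made earlier; portions every 2.0 h |  |
| ash | 0.11 M | 0.18 M (in portions, 3) | run made earlier; portions every 2.0 h |  |
| birch | 0.11 M | 0.21 M (in portions, 3) | run made earlier; portions every 2.0 h |  |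
| maple | 0.17 M | 0.22 M (in portions, 3) | run made earlier; portions every 2.0 h |  |
| zeta | 0.11 M | 0.220 M (in portions, 3) | the portions of partner follow each other after 2.0 h, the first at the start | 6.0 h |
| alpha | 0.40 M | 0.150 M | everything together at the start | 6.0 h |

| run | time / h | target / % | starting material / % |
|---|---|---|---|
| cedar | 0.667 | 0.2 | 86.7 |
| cedar | 1.33 | 0.2 | 76.5 |
| cedar | 2.00 | 0.6 | 67.2 |
| cedar | 2.50 | 1.5 | 61.1 |
| cedar | 3.00 | 2.5 | 55.6 |
| ash | 0.667 | 0 | 86.4 |
| ash | 1.33 | 0 | 75.3 |
| ash | 2.00 | 1.7 | 66.7 |
| ash | 2.50 | 2.0 | 61.4 |
| ash | 3.00 | 2.8 | 55.9 |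
| birch | 0.250 | 0.1 | 94.6 |
| birch | 0.417 | 0 | 91.2 |
| birch | 0.833 | 0.3 | 84.0 |
| birch | 1.50 | 0.8 | 73.2 |
| birch | 3.00 | 3.4 | 55.6 |
| maple | 0.250 | 0 | 94.8 |
| maple | 0.833 | 0.2 | 84.2 |
| maple | 1.33 | 0.4 | 75.7 |
| maple | 2.00 | 1.4 | 66.7 |
| maple | 3.00 | 3.6 | 56.2 |

(scatter of a reading: 0.3 percentage points)

- the numbers in the tables scatter by 0.3 percentage points (one standard deviation)

1. which of the two ends with the higher amount of target, in percent of the starting material charged ("neither" if they lie within 2 percentage points) (zeta / alpha / neither)
2. target at the end, in percent of the starting material charged, zeta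
3. target at the end, in percent of the starting material charged, alpha

The reckoning made here takes the slope of target as κ(1−a)D, where a is the fraction of starting material remaining and D the partner added so far. Target then follows the exposure E, the time integral of (1−a)D. Per unit of charge, the portions give 0.372 h at 3.00 h, and the four runs pooled there give κ = 0.435 L mol⁻¹ h⁻¹.

In zeta the curve leaves the origin with zero slope and steepens as starting material opens. It has knees at 2.0 h and 4.00 h, where the slope steps up, and reaches 1.10% and 6.72% at those two times. By 6.0 h the weighted time is 1.95 h, so the exposure is 1540 M·s and the reckoned target 18.6%, still climbing with no plateau. Alpha has exposure 1330 M·s and reckoned target 16.1%. That amount of target takes 42.9% of alpha's partner, more than the 9.31% of zeta's, so this reckoning expects zeta ahead, with alpha falling further below its number.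

The forecast names zeta, with 15.3% for zeta and 12% for alpha, both lower than the reckoning here , and it reads from the runs “so target % does not depend on starting-material concentration”.

The flask gives 16.3% in zeta and 11.0% in alpha, so zeta ends higher.

    target ⇌ isomer of the product (K = 0.130, k = 0.190 h⁻¹)
    2 open intermediate → homo product (k = 2.20 L mol⁻¹ h⁻¹)
    partner → second intermediate (k = 0.180 h⁻¹)
    open intermediate → side product (k = 0.0630 h⁻¹)
    open intermediate + second intermediate → target (k = 2.90 L mol⁻¹ h⁻¹)
    starting material ⇌ open intermediate (K = 2.50, k = 0.220 h⁻¹)

Exposure separates the two flasks by a factor 1.16, target by 1.48. Part of that gap comes from alpha's concentration of starting material, far above the runs' range: with zeta's concentration, alpha gives 19.0% instead of 11.0%. In zeta, the time given and the dosing of partner act together on the end value: without the dosing zeta gives 25.5%, and at ten times the time 53.2%. Alpha, given the same longer time, gives 27.1%. Zeta itself returns 0.382 L mol⁻¹ h⁻¹ per unit of exposure. A neighbour of zeta with 0.13 M of partner has exposure 911 M·s, which gives 9.67%; the flask gives 10.4%.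

Readings and results were generated by integration for substances that don't exist.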